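The flavonol is disconnected at its pyranone carbonyl: C4 of ring C sits between C4a of the phloroglucinol-derived ring A and C3, so C4 is brought in as carbon monoxide. A single palladium/copper three-component coupling unites 2,4,6-tris(benzyloxy)iodobenzene, CO and an enantiopure 5-ethynyl-2,3-dihydrobenzofuran, making C4a–C4 and C4–C3 at once and giving an aryl ynone that contains the whole C6–C3–C6 carbon set. The alkyne partner already carries the trans-(2R,3S) dihydrobenzofuran with its guaiacyl ring, set earlier by an enantioselective rhodium-carbenoid C–H insertion and C3 epimerisation. Ring C is then closed, hydroxylated at C3 and unmasked.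

Key step: step 12

Assumption: the (S)-configured catalyst Rh2(S-PTTL)4 is taken to give the 2R insertion product (if the opposite sense appears, the (R)-configured catalyst is used and nothing else changes); compounds 3 and 16 are treated as catalogue materials.

Step 1
Reactants: 1 5-bromo-2,3-dihydroxybenzaldehyde
Product: 2 3-(benzyloxy)-5-bromo-2-hydroxybenzaldehyde
Conditions: NaH (2.2 equiv), THF/DMSO, 0 °C to rt; BnBr (1.0 equiv); aq. HCl work-up
Reagents that add atoms: benzyl bromide BrCc1ccccc1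
Why: Regioselective Williamson etherification of the catecholate dianion, in which the 2-phenoxide is conjugated with and chelated to the formyl group, so the more nucleophilic 3-phenoxide should take the single equivalent of benzyl bromide.

Step 2
Reactants: 2 3-(benzyloxy)-5-bromo-2-hydroxybenzaldehyde; 3 [4-(benzyloxy)-3-methoxyphenyl]methanol
Product: 4 3-(benzyloxy)-2-{[4-(benzyloxy)-3-methoxyphenyl]methoxy}-5-bromobenzaldehyde
Conditions: PPh3, DIAD, THF, 0 °C to rt
Reagents that add atoms: none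
Why: Mitsunobu etherification of an acidic salicylaldehyde-type phenol with a primary benzylic alcohol, run under neutral conditions that suit the acid-labile 4-alkoxybenzyl ether being formed.

Step 3
Reactants: 4 3-(benzyloxy)-2-{[4-(benzyloxy)-3-methoxyphenyl]methoxy}-5-bromobenzaldehyde
Product: 6 2-(3-(benzyloxy)-2-{[4-(benzyloxy)-3-methoxyphenyl]methoxy}-5-bromophenyl)acetonitrile, via N-(1-tosylvinyl)formamide 5 (not isolated)
Conditions: TosMIC, KOt-Bu, DME, −50 °C; then MeOH, reflux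
Reagents that add atoms: tosylmethyl isocyanide Cc1ccc(cc1)S(=O)(=O)C[N+]#[C-]
Why: van Leusen reductive cyanation, in which the TosMIC anion adds to the aldehyde to give formamide 5 and methanolic alkoxide then removes the formyl group and expels sulfinate to leave the one-carbon-homologated nitrile; adding the aldehyde at low temperature in an aprotic solvent before methanol should suppress oxazole formation.

Step 4
Reactants: 6 2-(3-(benzyloxy)-2-{[4-(benzyloxy)-3-methoxyphenyl]methoxy}-5-bromophenyl)acetonitrile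
Product: 7 2-(3-(benzyloxy)-2-{[4-(benzyloxy)-3-methoxyphenyl]methoxy}-5-bromophenyl)acetic acid
Conditions: KOH, EtOH/H2O, reflux; then cold dilute HCl to pH 3
Reagents that add atoms: water O
Why: Alkaline nitrile hydrolysis, chosen over an acidic Pinner alcoholysis because the 4-alkoxybenzyl aryl ether would be solvolysed by acid while the aryl bromide and benzyl ethers are inert to hydroxide.

Step 5
Reactants: 7 2-(3-(benzyloxy)-2-{[4-(benzyloxy)-3-methoxyphenyl]methoxy}-5-bromophenyl)acetic acid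
Product: 8 methyl 2-(3-(benzyloxy)-2-{[4-(benzyloxy)-3-methoxyphenyl]methoxy}-5-bromophenyl)acetate
Conditions: MeI, K2CO3, DMF, rt
Reagents that add atoms: iodomethane CI
Why: SN2 O-alkylation of the carboxylate, a mildly basic esterification that avoids the acid of a Fischer esterification.

Step 6
Reactants: 8 methyl 2-(3-(benzyloxy)-2-{[4-(benzyloxy)-3-methoxyphenyl]methoxy}-5-bromophenyl)acetate
Product: 9 methyl 2-diazo-2-(3-(benzyloxy)-2-{[4-(benzyloxy)-3-methoxyphenyl]methoxy}-5-bromophenyl)acetate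
Conditions: p-ABSA, DBU, MeCN, 0 °C to rt
Reagents that add atoms: 4-acetamidobenzenesulfonyl azide CC(=O)Nc1ccc(cc1)S(=O)(=O)N=[N+]=[N-]
Why: Regitz diazo transfer to the DBU-generated enolate of an arylacetate, the standard route to aryldiazoacetates.

Step 7
Reactants: 9 methyl 2-diazo-2-(3-(benzyloxy)-2-{[4-(benzyloxy)-3-methoxyphenyl]methoxy}-5-bromophenyl)acetate
Product: 11 methyl (2R,3R)-7-(benzyloxy)-2-[4-(benzyloxy)-3-methoxyphenyl]-5-bromo-2,3-dihydrobenzofuran-3-carboxylate (trans), via cis ester 10 (not isolated)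
Conditions: Rh2(S-PTTL)4 [dirhodium tetrakis(N-phthaloyl-(S)-tert-leucinate)] (1 mol%), toluene, −60 °C to rt; then NaOMe (0.5 equiv), MeOH, rt
Reagents that add atoms: none
Why: Intramolecular rhodium-carbenoid 1,5 C–H insertion into the ether-activated, electron-rich benzylic methylene, where the chiral carboxylate ligands select one enantiotopic hydrogen and set C2 as R in the kinetic cis ester 10; methoxide then epimerises C3 through the ester enolate to the more stable trans isomer, and C2 should hold because ring opening would be the reverse of a disfavoured 5-endo-trig closure (the optical purity can be raised by crystallisation of 11 or 12 if required).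

Step 8
Reactants: 11 methyl (2R,3R)-7-(benzyloxy)-2-[4-(benzyloxy)-3-methoxyphenyl]-5-bromo-2,3-dihydrobenzofuran-3-carboxylate
Product: 12 [(2R,3S)-7-(benzyloxy)-2-[4-(benzyloxy)-3-methoxyphenyl]-5-bromo-2,3-dihydrobenzofuran-3-yl]methanol
Conditions: LiBH4, THF, 0 °C to rt; aq. NH4Cl
Reagents that add atoms: none
Why: Hydride reduction of the ester by LiBH4, which leaves the aryl bromide and ethers alone; the trans arrangement is already the thermodynamic one, so C3 is not at risk (the descriptor changes from R to S only through the priority change at C3).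

Step 9
Reactants: 12 [(2R,3S)-7-(benzyloxy)-2-[4-(benzyloxy)-3-methoxyphenyl]-5-bromo-2,3-dihydrobenzofuran-3-yl]methanol
Product: 13 tert-butyl{[(2R,3S)-7-(benzyloxy)-2-[4-(benzyloxy)-3-methoxyphenyl]-5-bromo-2,3-dihydrobenzofuran-3-yl]methoxy}dimethylsilane
Conditions: TBSCl, imidazole, DMF, rt
Reagents that add atoms: tert-butyldimethylsilyl chloride CC(C)(C)[Si](C)(C)Cl
Why: Imidazole-promoted silylation of a primary alcohol, which masks the hydroxyl group that would otherwise intercept the aroyl–palladium intermediate of step 12.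

Step 10
Reactants: 13 tert-butyl{[(2R,3S)-7-(benzyloxy)-2-[4-(benzyloxy)-3-methoxyphenyl]-5-bromo-2,3-dihydrobenzofuran-3-yl]methoxy}dimethylsilane
Product: 15 tert-butyl{[(2R,3S)-7-(benzyloxy)-2-[4-(benzyloxy)-3-methoxyphenyl]-5-ethynyl-2,3-dihydrobenzofuran-3-yl]methoxy}dimethylsilane, via trimethylsilyl alkyne 14 (not isolated)
Conditions: ethynyltrimethylsilane, Pd(PhCN)2Cl2 (3 mol%), [HP(t-Bu)3]BF4 (6 mol%), CuI (2 mol%), i-Pr2NH, dioxane, rt to 45 °C; then K2CO3, MeOH, rt
Reagents that add atoms: ethynyltrimethylsilane C#C[Si](C)(C)C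
Why: Sonogashira coupling of the electron-rich aryl bromide with a bulky trialkylphosphine catalyst that activates aryl bromides near room temperature, followed by methanolysis of the alkynyl C–Si bond, which is far more labile than the alkyl silyl ether.

Step 11
Reactants: 16 1,3,5-tris(benzyloxy)benzene
Product: 17 1,3,5-tris(benzyloxy)-2-iodobenzene
Conditions: NIS (1.05 equiv), DMF, 0 °C to rt, dark
Reagents that add atoms: N-iodosuccinimide O=C1CCC(=O)N1I
Why: Electrophilic aromatic iodination of a highly activated ring whose three open positions are equivalent, so one mono-iodide should form and one equivalent of NIS at low temperature limits di-iodination.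

Step 12
Reactants: 15 tert-butyl{[(2R,3S)-7-(benzyloxy)-2-[4-(benzyloxy)-3-methoxyphenyl]-5-ethynyl-2,3-dihydrobenzofuran-3-yl]methoxy}dimethylsilane; 17 1,3,5-tris(benzyloxy)-2-iodobenzene; 18 carbon monoxide
Product: 19 3-[(2R,3S)-7-(benzyloxy)-2-[4-(benzyloxy)-3-methoxyphenyl]-3-{[(tert-butyldimethylsilyl)oxy]methyl}-2,3-dihydrobenzofuran-5-yl]-1-[2,4,6-tris(benzyloxy)phenyl]prop-2-yn-1-one
Conditions: Pd(PPh3)2Cl2 (5 mol%), CuI (5 mol%), Et3N (3 equiv), THF, CO (3 bar), 40 °C, slow addition of 15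
Reagents that add atoms: none
Why: Zerovalent palladium, formed in situ from Pd(PPh3)2Cl2, adds oxidatively to the C–I bond of 17, CO inserts to give the aroyl–palladium species, the copper acetylide of 15 transmetalates and reductive elimination releases ynone 19, so C4a–C4 and C4–C3 of the future chromone arise in one operation. The closest known reaction type is the carbonylative Sonogashira coupling of aryl iodides with terminal alkynes to aryl alkynyl ketones, the usual entry to flavone precursors. No ring is closed and no stereocentre is created; C2 and C3 of the dihydrobenzofuran are remote from the reacting alkyne terminus and should be untouched by the neutral tertiary-amine medium. The selectivity required is CO insertion ahead of alkynyl transfer: the two ortho benzyloxy groups slow direct aryl–alkynyl coupling while the electron-rich aryl group migrates readily to CO, and CO pressure with slow addition of 15 keeps the aryl–palladium intermediate saturated with CO. Because 17 is symmetric about its C–I axis, either ortho oxygen can later close ring C and no regiochemical issue arises, and Et3N is used in place of a secondary amine so that the ynone is not consumed by conjugate addition.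

Step 13
Reactants: 19 3-[(2R,3S)-7-(benzyloxy)-2-[4-(benzyloxy)-3-methoxyphenyl]-3-{[(tert-butyldimethylsilyl)oxy]methyl}-2,3-dihydrobenzofuran-5-yl]-1-[2,4,6-tris(benzyloxy)phenyl]prop-2-yn-1-one
Product: 20 1-[2,4-bis(benzyloxy)-6-hydroxyphenyl]-3-[(2R,3S)-7-(benzyloxy)-2-[4-(benzyloxy)-3-methoxyphenyl]-3-{[(tert-butyldimethylsilyl)oxy]methyl}-2,3-dihydrobenzofuran-5-yl]prop-2-yn-1-one
Conditions: BCl3 (1.1 equiv), CH2Cl2, −78 °C; aq. work-up
Reagents that add atoms: none
Why: Chelation-controlled Lewis-acid ether cleavage, in which BCl3 bridges the ynone carbonyl and one flanking benzyloxy oxygen in a six-membered chelate and chloride removes that benzyl group; the unchelated benzyl ethers and the silyl ether should survive one equivalent at −78 °C, and the two ortho groups are equivalent, so a single phenol results.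

Step 14
Reactants: 20 1-[2,4-bis(benzyloxy)-6-hydroxyphenyl]-3-[(2R,3S)-7-(benzyloxy)-2-[4-(benzyloxy)-3-methoxyphenyl]-3-{[(tert-butyldimethylsilyl)oxy]methyl}-2,3-dihydrobenzofuran-5-yl]prop-2-yn-1-one
Product: 22 5,7-bis(benzyloxy)-2-[(2R,3S)-7-(benzyloxy)-2-[4-(benzyloxy)-3-methoxyphenyl]-3-{[(tert-butyldimethylsilyl)oxy]methyl}-2,3-dihydrobenzofuran-5-yl]-4H-chromen-4-one, via diethylamino enone 21 (not isolated)
Conditions: Et2NH, EtOH/THF, rt to 40 °C
Reagents that add atoms: none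
Why: Amine-mediated cyclisation of an ortho-hydroxyaryl ynone, in which diethylamine adds to the alkyne to give β-amino enone 21 and the phenol then displaces the amine at the same carbon, which enforces six-membered (formally 6-endo) closure to the flavone and excludes the 5-exo aurone pathway.

Step 15
Reactants: 22 5,7-bis(benzyloxy)-2-[(2R,3S)-7-(benzyloxy)-2-[4-(benzyloxy)-3-methoxyphenyl]-3-{[(tert-butyldimethylsilyl)oxy]methyl}-2,3-dihydrobenzofuran-5-yl]-4H-chromen-4-one
Product: 25 5,7-bis(benzyloxy)-2-[(2R,3S)-7-(benzyloxy)-2-[4-(benzyloxy)-3-methoxyphenyl]-3-(hydroxymethyl)-2,3-dihydrobenzofuran-5-yl]-3-hydroxy-4H-chromen-4-one, via flavone epoxide 23 (not isolated), via silylated flavonol 24 (not isolated)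
Conditions: DMDO (acetone solution), CH2Cl2, 0 °C; concentrate; TsOH·H2O (0.2 equiv), CH2Cl2, rt; then MeOH, rt
Reagents that add atoms: dimethyldioxirane CC1(C)OO1
Why: Dioxirane epoxidation of the C2=C3 bond of a 5-O-protected flavone, then acid-catalysed opening of the 2,3-epoxide (C2 oxocarbenium, loss of H3) to the 3-hydroxyflavone; methanol added to the same acidic solution then cleaves the primary silyl ether, while the benzyl ethers and both stereocentres should be inert to catalytic TsOH at room temperature.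

Step 16
Reactants: 25 5,7-bis(benzyloxy)-2-[(2R,3S)-7-(benzyloxy)-2-[4-(benzyloxy)-3-methoxyphenyl]-3-(hydroxymethyl)-2,3-dihydrobenzofuran-5-yl]-3-hydroxy-4H-chromen-4-one
Product: 26 2,3-dehydrosilychristin; 3,5,7-trihydroxy-2-[(2R,3S)-7-hydroxy-2-(4-hydroxy-3-methoxyphenyl)-3-(hydroxymethyl)-2,3-dihydrobenzofuran-5-yl]-4H-chromen-4-one
Conditions: H2 (1 atm), Pd/C (10%), THF/MeOH, rt, stopped at full conversion
Reagents that add atoms: none
Why: Catalytic hydrogenolysis of four aryl benzyl ethers, which cleave much faster than the cyclic benzylic C2–O bond of the dihydrobenzofuran or the flavonol C2=C3 bond, so stopping at complete debenzylation should give 26 with C2 (R) and C3 (S) intact.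

Compound list
1 | 5-bromo-2,3-dihydroxybenzaldehyde | O=Cc1cc(Br)cc(O)c1O | starting material
2 | 3-(benzyloxy)-5-bromo-2-hydroxybenzaldehyde | O=Cc1cc(Br)cc(OCc2ccccc2)c1O | intermediate
3 | [4-(benzyloxy)-3-methoxyphenyl]methanol | COc1cc(CO)ccc1OCc1ccccc1 | starting material
4 | 3-(benzyloxy)-2-{[4-(benzyloxy)-3-methoxyphenyl]methoxy}-5-bromobenzaldehyde | O=Cc1cc(Br)cc(OCc2ccccc2)c1OCc1ccc(OCc2ccccc2)c(OC)c1 | intermediate
5 | N-[2-(3-(benzyloxy)-2-{[4-(benzyloxy)-3-methoxyphenyl]methoxy}-5-bromophenyl)-1-tosylethenyl]formamide | O=CNC(=Cc1cc(Br)cc(OCc2ccccc2)c1OCc1ccc(OCc2ccccc2)c(OC)c1)S(=O)(=O)c1ccc(C)cc1 | intermediate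
6 | 2-(3-(benzyloxy)-2-{[4-(benzyloxy)-3-methoxyphenyl]methoxy}-5-bromophenyl)acetonitrile | N#CCc1cc(Br)cc(OCc2ccccc2)c1OCc1ccc(OCc2ccccc2)c(OC)c1 | intermediate
7 | 2-(3-(benzyloxy)-2-{[4-(benzyloxy)-3-methoxyphenyl]methoxy}-5-bromophenyl)acetic acid | OC(=O)Cc1cc(Br)cc(OCc2ccccc2)c1OCc1ccc(OCc2ccccc2)c(OC)c1 | intermediate
8 | methyl 2-(3-(benzyloxy)-2-{[4-(benzyloxy)-3-methoxyphenyl]methoxy}-5-bromophenyl)acetate | COC(=O)Cc1cc(Br)cc(OCc2ccccc2)c1OCc1ccc(OCc2ccccc2)c(OC)c1 | intermediate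
9 | methyl 2-diazo-2-(3-(benzyloxy)-2-{[4-(benzyloxy)-3-methoxyphenyl]methoxy}-5-bromophenyl)acetate | COC(=O)C(=[N+]=[N-])c1cc(Br)cc(OCc2ccccc2)c1OCc1ccc(OCc2ccccc2)c(OC)c1 | intermediate
10 | methyl (2R,3S)-7-(benzyloxy)-2-[4-(benzyloxy)-3-methoxyphenyl]-5-bromo-2,3-dihydrobenzofuran-3-carboxylate (cis) | COc1cc([C@@H]2Oc3c(OCc4ccccc4)cc(Br)cc3[C@@H]2C(=O)OC)ccc1OCc1ccccc1 | intermediate
11 | methyl (2R,3R)-7-(benzyloxy)-2-[4-(benzyloxy)-3-methoxyphenyl]-5-bromo-2,3-dihydrobenzofuran-3-carboxylate (trans) | COc1cc([C@@H]2Oc3c(OCc4ccccc4)cc(Br)cc3[C@H]2C(=O)OC)ccc1OCc1ccccc1 | intermediate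
12 | [(2R,3S)-7-(benzyloxy)-2-[4-(benzyloxy)-3-methoxyphenyl]-5-bromo-2,3-dihydrobenzofuran-3-yl]methanol (trans) | COc1cc([C@@H]2Oc3c(OCc4ccccc4)cc(Br)cc3[C@H]2CO)ccc1OCc1ccccc1 | intermediate
13 | tert-butyl{[(2R,3S)-7-(benzyloxy)-2-[4-(benzyloxy)-3-methoxyphenyl]-5-bromo-2,3-dihydrobenzofuran-3-yl]methoxy}dimethylsilane | COc1cc([C@@H]2Oc3c(OCc4ccccc4)cc(Br)cc3[C@H]2CO[Si](C)(C)C(C)(C)C)ccc1OCc1ccccc1 | intermediate
14 | tert-butyl{[(2R,3S)-7-(benzyloxy)-2-[4-(benzyloxy)-3-methoxyphenyl]-5-[(trimethylsilyl)ethynyl]-2,3-dihydrobenzofuran-3-yl]methoxy}dimethylsilane | COc1cc([C@@H]2Oc3c(OCc4ccccc4)cc(C#C[Si](C)(C)C)cc3[C@H]2CO[Si](C)(C)C(C)(C)C)ccc1OCc1ccccc1 | intermediate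
15 | tert-butyl{[(2R,3S)-7-(benzyloxy)-2-[4-(benzyloxy)-3-methoxyphenyl]-5-ethynyl-2,3-dihydrobenzofuran-3-yl]methoxy}dimethylsilane | COc1cc([C@@H]2Oc3c(OCc4ccccc4)cc(C#C)cc3[C@H]2CO[Si](C)(C)C(C)(C)C)ccc1OCc1ccccc1 | intermediate
16 | 1,3,5-tris(benzyloxy)benzene | c1ccc(COc2cc(OCc3ccccc3)cc(OCc3ccccc3)c2)cc1 | starting material
17 | 1,3,5-tris(benzyloxy)-2-iodobenzene | Ic1c(OCc2ccccc2)cc(OCc2ccccc2)cc1OCc1ccccc1 | intermediate
18 | carbon monoxide | [C-]#[O+] | starting material
19 | 3-[(2R,3S)-7-(benzyloxy)-2-[4-(benzyloxy)-3-methoxyphenyl]-3-{[(tert-butyldimethylsilyl)oxy]methyl}-2,3-dihydrobenzofuran-5-yl]-1-[2,4,6-tris(benzyloxy)phenyl]prop-2-yn-1-one | COc1cc([C@@H]2Oc3c(OCc4ccccc4)cc(C#CC(=O)c4c(OCc5ccccc5)cc(OCc5ccccc5)cc4OCc4ccccc4)cc3[C@H]2CO[Si](C)(C)C(C)(C)C)ccc1OCc1ccccc1 | intermediate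
20 | 1-[2,4-bis(benzyloxy)-6-hydroxyphenyl]-3-[(2R,3S)-7-(benzyloxy)-2-[4-(benzyloxy)-3-methoxyphenyl]-3-{[(tert-butyldimethylsilyl)oxy]methyl}-2,3-dihydrobenzofuran-5-yl]prop-2-yn-1-one | COc1cc([C@@H]2Oc3c(OCc4ccccc4)cc(C#CC(=O)c4c(O)cc(OCc5ccccc5)cc4OCc4ccccc4)cc3[C@H]2CO[Si](C)(C)C(C)(C)C)ccc1OCc1ccccc1 | intermediate
21 | 1-[2,4-bis(benzyloxy)-6-hydroxyphenyl]-3-(diethylamino)-3-[(2R,3S)-7-(benzyloxy)-2-[4-(benzyloxy)-3-methoxyphenyl]-3-{[(tert-butyldimethylsilyl)oxy]methyl}-2,3-dihydrobenzofuran-5-yl]prop-2-en-1-one | COc1cc([C@@H]2Oc3c(OCc4ccccc4)cc(C(=CC(=O)c4c(O)cc(OCc5ccccc5)cc4OCc4ccccc4)N(CC)CC)cc3[C@H]2CO[Si](C)(C)C(C)(C)C)ccc1OCc1ccccc1 | intermediate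
22 | 5,7-bis(benzyloxy)-2-[(2R,3S)-7-(benzyloxy)-2-[4-(benzyloxy)-3-methoxyphenyl]-3-{[(tert-butyldimethylsilyl)oxy]methyl}-2,3-dihydrobenzofuran-5-yl]-4H-chromen-4-one | COc1cc([C@@H]2Oc3c(OCc4ccccc4)cc(-c4cc(=O)c5c(OCc6ccccc6)cc(OCc6ccccc6)cc5o4)cc3[C@H]2CO[Si](C)(C)C(C)(C)C)ccc1OCc1ccccc1 | intermediate
23 | 2,3-epoxide of 22 (mixture of epoxide diastereomers) | COc1cc([C@@H]2Oc3c(OCc4ccccc4)cc(C45OC4C(=O)c4c(OCc6ccccc6)cc(OCc6ccccc6)cc4O5)cc3[C@H]2CO[Si](C)(C)C(C)(C)C)ccc1OCc1ccccc1 | intermediate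
24 | 5,7-bis(benzyloxy)-2-[(2R,3S)-7-(benzyloxy)-2-[4-(benzyloxy)-3-methoxyphenyl]-3-{[(tert-butyldimethylsilyl)oxy]methyl}-2,3-dihydrobenzofuran-5-yl]-3-hydroxy-4H-chromen-4-one | COc1cc([C@@H]2Oc3c(OCc4ccccc4)cc(-c4oc5cc(OCc6ccccc6)cc(OCc6ccccc6)c5c(=O)c4O)cc3[C@H]2CO[Si](C)(C)C(C)(C)C)ccc1OCc1ccccc1 | intermediate
25 | 5,7-bis(benzyloxy)-2-[(2R,3S)-7-(benzyloxy)-2-[4-(benzyloxy)-3-methoxyphenyl]-3-(hydroxymethyl)-2,3-dihydrobenzofuran-5-yl]-3-hydroxy-4H-chromen-4-one | COc1cc([C@@H]2Oc3c(OCc4ccccc4)cc(-c4oc5cc(OCc6ccccc6)cc(OCc6ccccc6)c5c(=O)c4O)cc3[C@H]2CO)ccc1OCc1ccccc1 | intermediate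
26 | 2,3-dehydrosilychristin; 3,5,7-trihydroxy-2-[(2R,3S)-7-hydroxy-2-(4-hydroxy-3-methoxyphenyl)-3-(hydroxymethyl)-2,3-dihydrobenzofuran-5-yl]-4H-chromen-4-one | COc1cc([C@@H]2Oc3c(O)cc(-c4oc5cc(O)cc(O)c5c(=O)c4O)cc3[C@H]2CO)ccc1O | target

Total step count: 16. Longest linear sequence: 15 steps (steps 1 to 10, then 12 to 16, from 1 to 26); the iodide branch adds step 11.

Steps most likely to fail

Step 12. The alkynyl group may transfer to aryl–palladium before CO has inserted (direct coupling), the alkyne may dimerise oxidatively, or oxidative addition into the hindered, electron-rich iodide may stall. The fallback sets out from 16 and 15 and comes back at 19. Vilsmeier–Haack formylation of 16 (POCl3, DMF) should give 2,4,6-tris(benzyloxy)benzaldehyde F1. The lithium acetylide of 15 (LiHMDS, THF, −78 °C) adds to F1 to give the propargylic alcohol 3-[(2R,3S)-dihydrobenzofuran-5-yl]-1-[2,4,6-tris(benzyloxy)phenyl]prop-2-yn-1-ol F2 as a pair of carbinol epimers. Both epimers converge on ynone 19 on oxidation with MnO2 in CH2Cl2.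

Step 15. Oxygen transfer to benzylic C–H bonds (C2–H of the dihydrobenzofuran, the OCH2Ph groups) or to the electron-rich arenes may compete with the slow epoxidation of the electron-poor C2=C3 bond. The fallback sets out from 22 and comes back at 25. Carbonyl-directed C3 lithiation (LDA, THF, −78 °C) and quenching with B(OMe)3 should give the flavone 3-boronic acid dimethyl ester F4. Oxidation with H2O2/AcOH gives 24, and TsOH·H2O in MeOH/CH2Cl2 then removes the silyl group to give 25.

Step 13. Chloride may add to the Lewis-acid-activated ynone, or further benzyl ethers or the silyl ether may be lost. The fallback sets out from 19 and comes back at 22. Diethylamine is added first (EtOH/THF, rt) to give the vinylogous amide 3-(diethylamino)-1-[2,4,6-tris(benzyloxy)phenyl]prop-2-en-1-one F3, which no longer carries an electrophilic alkyne. BCl3 at −78 °C then removes one ortho benzyl group through the strongly chelating enaminone carbonyl to give 21. On acidic work-up and brief warming in EtOH, the phenol of 21 displaces the amine to give flavone 22.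

Further compounds
F1 | step 12 | 2,4,6-tris(benzyloxy)benzaldehyde | O=Cc1c(OCc2ccccc2)cc(OCc2ccccc2)cc1OCc1ccccc1
F2 | step 12 | 3-[(2R,3S)-7-(benzyloxy)-2-[4-(benzyloxy)-3-methoxyphenyl]-3-{[(tert-butyldimethylsilyl)oxy]methyl}-2,3-dihydrobenzofuran-5-yl]-1-[2,4,6-tris(benzyloxy)phenyl]prop-2-yn-1-ol (carbinol epimers) | COc1cc([C@@H]2Oc3c(OCc4ccccc4)cc(C#CC(O)c4c(OCc5ccccc5)cc(OCc5ccccc5)cc4OCc4ccccc4)cc3[C@H]2CO[Si](C)(C)C(C)(C)C)ccc1OCc1ccccc1
F3 | step 13 | 3-(diethylamino)-3-[(2R,3S)-7-(benzyloxy)-2-[4-(benzyloxy)-3-methoxyphenyl]-3-{[(tert-butyldimethylsilyl)oxy]methyl}-2,3-dihydrobenzofuran-5-yl]-1-[2,4,6-tris(benzyloxy)phenyl]prop-2-en-1-one | COc1cc([C@@H]2Oc3c(OCc4ccccc4)cc(C(=CC(=O)c4c(OCc5ccccc5)cc(OCc5ccccc5)cc4OCc4ccccc4)N(CC)CC)cc3[C@H]2CO[Si](C)(C)C(C)(C)C)ccc1OCc1ccccc1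
F4 | step 15 | dimethyl {5,7-bis(benzyloxy)-2-[(2R,3S)-7-(benzyloxy)-2-[4-(benzyloxy)-3-methoxyphenyl]-3-{[(tert-butyldimethylsilyl)oxy]methyl}-2,3-dihydrobenzofuran-5-yl]-4-oxo-4H-chromen-3-yl}boronate | COc1cc([C@@H]2Oc3c(OCc4ccccc4)cc(-c4oc5cc(OCc6ccccc6)cc(OCc6ccccc6)c5c(=O)c4B(OC)OC)cc3[C@H]2CO[Si](C)(C)C(C)(C)C)ccc1OCc1ccccc1
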